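**Strategy**

Ring A is disconnected at C4a–C5 and C8–C8a (chromanone numbering), which divides the target into a four-carbon C5–C8 unit and the C4a=C8a vinylogous-ester double bond shared by rings A and B. The 5-hydroxy-7-oxo pattern is read as a Chan-type 1,3-bis(silyloxy)diene bearing the lavandulyl chain; C4a=C8a as the enone of an enantiopure 2,3-dimethyldihydropyranone whose 5-sulfinyl group makes it an alkyne equivalent. One [4+2] cycloaddition, sulfoxide elimination and aromatisation joins both chiral fragments into the 8-lavandulyl acylphloroglucinol chromanone with complete regiocontrol. C6 is then annulated with phenylpropynal, C8 prenylated with dearomatisation, and the lactone opened.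

Key step: step 10

**Remarks on the chemistry (assumptions)**
- Chromanone numbering (O1, C2, C3, C4, C4a, C5–C8, C8a) is used for the bicyclic core in the discussion; the target is written as its 5-hydroxy-4,7-dioxo tautomer.
- Racemic methyl phenyl sulfoxide is used, so 14, 15 and 16 are carried as mixtures of sulfur epimers; sulfur is expelled in step 10.
- Diene 10 is used as a mixture of double-bond isomers; both diene termini become aromatic carbons.
- The sense of induction of the chiral catalysts in steps 11 and 12 is proposed, not established; in each case the antipodal catalyst is the direct check.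

**Route**

Step 1
Reactants: 1 (4S)-4-benzyl-1,3-oxazolidin-2-one; 2 3-methylbut-2-enoyl chloride
Product: 3 (4S)-4-benzyl-3-(3-methylbut-2-enoyl)-1,3-oxazolidin-2-one
Conditions: n-BuLi, THF, −78 °C; then 2, −78 to 0 °C
Reagents that add atoms: none
Why: N-acylation of the lithiated oxazolidinone by the acid chloride (Evans imide formation) is routine and creates no stereocentre.

Step 2
Reactants: 3 (4S)-4-benzyl-3-(3-methylbut-2-enoyl)-1,3-oxazolidin-2-one; 4 1-bromo-3-methylbut-2-ene (prenyl bromide)
Product: 5 (4S)-4-benzyl-3-[(2S)-5-methyl-2-(prop-1-en-2-yl)hex-4-enoyl]-1,3-oxazolidin-2-one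
Conditions: NaN(SiMe3)2, THF, −78 °C; then 4, −78 to −30 °C
Reagents that add atoms: none
Why: Deconjugative Evans alkylation: the chelated dienolate is alkylated at its α-carbon on the face opposite the benzyl group, which should set the (2S) lavandulyl centre and leave the isopropenyl double bond out of conjugation.

Step 3
Reactants: 5 (4S)-4-benzyl-3-[(2S)-5-methyl-2-(prop-1-en-2-yl)hex-4-enoyl]-1,3-oxazolidin-2-one
Product: 6 (2S)-5-methyl-2-(prop-1-en-2-yl)hex-4-en-1-ol [(S)-lavandulol]
Conditions: LiBH4, H2O (1 equiv), Et2O, 0 °C; 1 M NaOH work-up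
Reagents that add atoms: none
Why: Reductive cleavage of the Evans imide by LiBH4 should give the primary alcohol without touching the stereocentre or the alkenes and returns the auxiliary.

Step 4
Reactants: 6 (2S)-5-methyl-2-(prop-1-en-2-yl)hex-4-en-1-ol
Product: 7 (3S)-3-(iodomethyl)-2,6-dimethylhepta-1,5-diene [(S)-lavandulyl iodide]
Conditions: PPh3, I2, imidazole, CH2Cl2, 0 °C to rt
Reagents that add atoms: iodine, II
Why: Appel-type iodination proceeds by SN2 displacement at the primary carbon, so the adjacent stereocentre is untouched.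

Step 5
Reactants: 8 methyl 3-oxobutanoate (methyl acetoacetate); 7 (3S)-3-(iodomethyl)-2,6-dimethylhepta-1,5-diene
Product: 9 methyl (6S)-9-methyl-3-oxo-6-(prop-1-en-2-yl)dec-8-enoate
Conditions: NaH, THF, 0 °C; n-BuLi, 0 °C; then 7, DMPU, 0 °C to rt; 1 M HCl work-up
Reagents that add atoms: none
Why: Weiler dianion alkylation: the γ-carbanion of the acetoacetate dianion is the more nucleophilic site and should displace the primary iodide by SN2 without creating a stereocentre.

Step 6
Reactants: 9 methyl (6S)-9-methyl-3-oxo-6-(prop-1-en-2-yl)dec-8-enoate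
Product: 10 (6R)-1-methoxy-9-methyl-6-(prop-1-en-2-yl)-1,3-bis(trimethylsilyloxy)deca-1,3,8-triene (mixture of diene geometries; the descriptor changes by priority only, the configuration is unchanged)
Conditions: Me3SiOTf (2.2 equiv), Et3N (2.5 equiv), Et2O, 0 °C to rt; ammonium salt layer removed under argon, used crude
Reagents that add atoms: trimethylsilyl trifluoromethanesulfonate, C[Si](C)(C)OS(=O)(=O)C(F)(F)F
Why: Double soft-enolisation and O-silylation of the β-ketoester gives the Chan-type 1,3-bis(silyloxy)diene, the second enolisation going toward C4 because C2 is already sp2.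

Step 7
Reactants: 11 methyl (3R)-3-hydroxybutanoate
Product: 12 methyl (2R,3R)-3-hydroxy-2-methylbutanoate
Conditions: LiN(iPr)2 (2.2 equiv), THF, −78 to −20 °C; MeI, DMPU, −78 to 0 °C; 1 M HCl work-up
Reagents that add atoms: iodomethane, CI
Why: Fráter–Seebach alkylation: the chelated lithium alkoxide–enolate is methylated anti to the C3 methyl group, which should set the anti (2R,3R) relationship that becomes the trans-2,3-dimethyl pattern of ring B.

Step 8
Reactants: 12 methyl (2R,3R)-3-hydroxy-2-methylbutanoate; 13 methyl phenyl sulfoxide (racemic)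
Product: 14 (3R,4R)-4-hydroxy-3-methyl-1-(phenylsulfinyl)pentan-2-one (both sulfur epimers)
Conditions: 13 (3.3 equiv), LiN(iPr)2 (3.3 equiv), THF, −78 °C; then 12, −78 to −20 °C; 1 M HCl work-up at 0 °C
Reagents that add atoms: none
Why: Claisen-type acylation of the α-sulfinyl carbanion by the ester (β-ketosulfoxide synthesis), with excess base covering the free hydroxyl; the product rests as its sulfinyl-stabilised enolate, which protects the α-methyl stereocentre.

Step 9
Reactants: 14 (3R,4R)-4-hydroxy-3-methyl-1-(phenylsulfinyl)pentan-2-one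
Product: 15 (2R,3R)-2,3-dimethyl-5-(phenylsulfinyl)-2,3-dihydro-4H-pyran-4-one (both sulfur epimers)
Conditions: Me2NCH(OMe)2, toluene, 60 °C; then AcOH, 60 °C
Reagents that add atoms: N,N-dimethylformamide dimethyl acetal, COC(OC)N(C)C
Why: Enaminone formation at the active methylene followed by 6-endo addition–elimination of the secondary hydroxyl (loss of Me2NH) is the standard route to 3-substituted chromones; the carbinol C–O bond is not broken, so both stereocentres are retained.

Step 10
Reactants: 10 (6R)-1-methoxy-9-methyl-6-(prop-1-en-2-yl)-1,3-bis(trimethylsilyloxy)deca-1,3,8-triene; 15 (2R,3R)-2,3-dimethyl-5-(phenylsulfinyl)-2,3-dihydro-4H-pyran-4-one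
Product: 17 (2R,3R)-5,7-dihydroxy-2,3-dimethyl-8-[(2R)-5-methyl-2-(prop-1-en-2-yl)hex-4-en-1-yl]-2,3-dihydro-4H-chromen-4-one, via sulfinyl cycloadduct 16 (not isolated)
Conditions: ZnBr2 (1.2 equiv), CH2Cl2, −40 °C to rt, then 40 °C; then 1 M HCl, THF, 0 °C
Reagents that add atoms: none
Why: ZnBr2 chelates the sulfinyl and C4 carbonyl oxygens of 15 and lowers the LUMO of the vinylogous-ester double bond, so the nucleophilic C4 terminus of diene 10 bonds to the oxygen-bearing β-carbon (future C8a) and the ketene-acetal carbon C1 to the sulfinyl-bearing α-carbon (future C4a), either as a concerted asynchronous [4+2] cycloaddition or as a Mukaiyama–Michael addition followed by ring closure; adduct 16 then loses PhSOH by thermal syn-elimination (sulfinyl and H-8a are necessarily cis at the new ring fusion), ejects MeOSiMe3 from the C5 ketal and aromatises on desilylation. The closest known reaction type is the Diels–Alder reaction of Brassard/Chan 1,3-bis(silyloxy)dienes with α-sulfinyl enones and sulfinylquinones followed by sulfoxide elimination, the sulfinyl alkene serving as an alkyne equivalent, together with cycloadditions of 3-activated chromones. Ring A is the only ring closed, by intermolecular [4+2] annulation giving the six-membered carbocycle with C4a–C5 and C8–C8a both new. No permanent stereocentre is created: the centres of 16 at C4a, C5, C8, C8a and sulfur become sp2 or are expelled, and C2/C3 of ring B are not involved and keep their thermodynamically preferred trans arrangement. The selectivity needed is regiochemical, lavandulyl at C8 next to O1 and not at C6, and it is secured by the polarity match between the γ-carbon of the diene and the β-carbon of the enone, which neither phloroglucinol alkylation nor chromanone cyclisation could guarantee. The sulfoxide also fixes the phloroglucinol oxidation level, which is why 15 and not the parent dihydropyranone is used.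

Step 11
Reactants: 17 (2R,3R)-5,7-dihydroxy-2,3-dimethyl-8-[(2R)-5-methyl-2-(prop-1-en-2-yl)hex-4-en-1-yl]-2,3-dihydro-4H-chromen-4-one; 18 3-phenylprop-2-ynal
Product: 19 (4S,7R,8R)-5-hydroxy-7,8-dimethyl-10-[(2R)-5-methyl-2-(prop-1-en-2-yl)hex-4-en-1-yl]-4-phenyl-3,4,7,8-tetrahydro-2H,6H-pyrano[3,2-g]chromene-2,6-dione (the 4-phenyl-dihydrocoumarin lactone closed between C6 and O7 of 17)
Conditions: (5aS,10bR)-2-mesityl-5a,10b-dihydro-4H,6H-indeno[2,1-b][1,2,4]triazolo[4,3-d][1,4]oxazin-2-ium chloride (10 mol %), toluene, 40 °C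
Reagents that add atoms: none
Why: Carbene-catalysed redox annulation (Coates–Claisen type): the ynal becomes an α,β-unsaturated acyl azolium that is intercepted by the free 7-OH/C6 enol unit (5-OH is locked in a hydrogen bond to C4=O and C6 is the only free ring carbon), and C–C bond formation then lactonisation should set the benzylic (S) centre under control of the chiral triazolium.

Step 12
Reactants: 19 (4S,7R,8R)-5-hydroxy-7,8-dimethyl-10-[(2R)-5-methyl-2-(prop-1-en-2-yl)hex-4-en-1-yl]-4-phenyl-3,4,7,8-tetrahydro-2H,6H-pyrano[3,2-g]chromene-2,6-dione; 20 3-methylbut-2-en-1-yl acetate (prenyl acetate)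
Product: 21 (4S,7R,8R,10S)-7,8-dimethyl-10-(3-methylbut-2-en-1-yl)-10-[(2R)-5-methyl-2-(prop-1-en-2-yl)hex-4-en-1-yl]-4-phenyl-3,4,7,8-tetrahydro-2H-pyrano[3,2-g]chromene-2,5,6(10H)-trione (C8-prenylated, dearomatised lactone; C8 of the chromanone is S)
Conditions: Pd2(dba)3 (2.5 mol %), N,N'-[(1R,2R)-cyclohexane-1,2-diyl]bis[2-(diphenylphosphanyl)benzamide] (7.5 mol %), Cs2CO3 (1.1 equiv), THF, 0 °C to rt
Reagents that add atoms: none
Why: Tsuji–Trost asymmetric allylic alkylation with dearomatisation: the 5-phenoxide attacks the unsubstituted terminus of the π-prenyl complex formed from zerovalent palladium through C8, the only ring carbon para to O5 that is not blocked (C6 is lactone-fused, C4a acyl-substituted, O-prenylation is reversible under the catalysis), and the chiral ligand pocket should select the face of C8 and set the (S) quaternary centre.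

Step 13
Reactants: 21 (4S,7R,8R,10S)-7,8-dimethyl-10-(3-methylbut-2-en-1-yl)-10-[(2R)-5-methyl-2-(prop-1-en-2-yl)hex-4-en-1-yl]-4-phenyl-3,4,7,8-tetrahydro-2H-pyrano[3,2-g]chromene-2,5,6(10H)-trione
Product: 22 (3S)-3-[(2R,3R,8S)-5-hydroxy-2,3-dimethyl-8-(3-methylbut-2-en-1-yl)-8-[(2R)-5-methyl-2-(prop-1-en-2-yl)hex-4-en-1-yl]-4,7-dioxo-3,4,7,8-tetrahydro-2H-chromen-6-yl]-3-phenylpropanoic acid (CNP0150579.1)
Conditions: LiOH (3 equiv), THF/H2O 3:1, 0 °C, brief; then 1 M HCl to pH 3
Reagents that add atoms: water, O
Why: Saponification of the enol lactone, the most electrophilic carbonyl, should free the acid and the 5-hydroxy-4,7-dioxo enol, the short cold treatment avoiding retro-oxa-Michael opening of ring B; no stereocentre is touched.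

**Compound list**

1 | (4S)-4-benzyl-1,3-oxazolidin-2-one | O=C1N[C@@H](Cc2ccccc2)CO1 | starting material
2 | 3-methylbut-2-enoyl chloride | CC(C)=CC(=O)Cl | starting material
3 | (4S)-4-benzyl-3-(3-methylbut-2-enoyl)-1,3-oxazolidin-2-one | CC(C)=CC(=O)N1[C@@H](Cc2ccccc2)COC1=O | intermediate
4 | 1-bromo-3-methylbut-2-ene | CC(C)=CCBr | starting material
5 | (4S)-4-benzyl-3-[(2S)-5-methyl-2-(prop-1-en-2-yl)hex-4-enoyl]-1,3-oxazolidin-2-one | C=C(C)[C@H](CC=C(C)C)C(=O)N1[C@@H](Cc2ccccc2)COC1=O | intermediate
6 | (2S)-5-methyl-2-(prop-1-en-2-yl)hex-4-en-1-ol | C=C(C)[C@H](CC=C(C)C)CO | intermediate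
7 | (3S)-3-(iodomethyl)-2,6-dimethylhepta-1,5-diene | C=C(C)[C@H](CC=C(C)C)CI | intermediate
8 | methyl 3-oxobutanoate | COC(=O)CC(C)=O | starting material
9 | methyl (6S)-9-methyl-3-oxo-6-(prop-1-en-2-yl)dec-8-enoate | C=C(C)[C@H](CC=C(C)C)CCC(=O)CC(=O)OC | intermediate
10 | (6R)-1-methoxy-9-methyl-6-(prop-1-en-2-yl)-1,3-bis(trimethylsilyloxy)deca-1,3,8-triene (diene geometry not defined) | C=C(C)[C@H](CC=C(C)C)CC=C(O[Si](C)(C)C)C=C(OC)O[Si](C)(C)C | intermediate
11 | methyl (3R)-3-hydroxybutanoate | O[C@H](C)CC(=O)OC | starting material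
12 | methyl (2R,3R)-3-hydroxy-2-methylbutanoate | O[C@H](C)[C@@H](C)C(=O)OC | intermediate
13 | methyl phenyl sulfoxide (racemic) | CS(=O)c1ccccc1 | starting material
14 | (3R,4R)-4-hydroxy-3-methyl-1-(phenylsulfinyl)pentan-2-one (sulfur epimers) | O[C@H](C)[C@@H](C)C(=O)CS(=O)c1ccccc1 | intermediate
15 | (2R,3R)-2,3-dimethyl-5-(phenylsulfinyl)-2,3-dihydro-4H-pyran-4-one (sulfur epimers) | O1[C@H](C)[C@@H](C)C(=O)C(S(=O)c2ccccc2)=C1 | intermediate
16 | (2R,3R)-5-methoxy-2,3-dimethyl-8-[(2R)-5-methyl-2-(prop-1-en-2-yl)hex-4-en-1-yl]-4a-(phenylsulfinyl)-5,7-bis(trimethylsilyloxy)-2,3,4a,5,8,8a-hexahydro-4H-chromen-4-one (transient centres at C4a, C5, C8, C8a and S not defined) | C=C(C)[C@H](CC=C(C)C)CC1C(O[Si](C)(C)C)=CC(OC)(O[Si](C)(C)C)C2(S(=O)c3ccccc3)C1O[C@H](C)[C@@H](C)C2=O | intermediate (not isolated)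
17 | (2R,3R)-5,7-dihydroxy-2,3-dimethyl-8-[(2R)-5-methyl-2-(prop-1-en-2-yl)hex-4-en-1-yl]-2,3-dihydro-4H-chromen-4-one | C=C(C)[C@H](CC=C(C)C)Cc1c(O)cc(O)c2c1O[C@H](C)[C@@H](C)C2=O | intermediate
18 | 3-phenylprop-2-ynal | O=CC#Cc1ccccc1 | starting material
19 | (4S,7R,8R)-5-hydroxy-7,8-dimethyl-10-[(2R)-5-methyl-2-(prop-1-en-2-yl)hex-4-en-1-yl]-4-phenyl-3,4,7,8-tetrahydro-2H,6H-pyrano[3,2-g]chromene-2,6-dione | C=C(C)[C@H](CC=C(C)C)Cc1c2OC(=O)C[C@@H](c3ccccc3)c2c(O)c2c1O[C@H](C)[C@@H](C)C2=O | intermediate
20 | 3-methylbut-2-en-1-yl acetate | CC(C)=CCOC(C)=O | starting material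
21 | (4S,7R,8R,10S)-7,8-dimethyl-10-(3-methylbut-2-en-1-yl)-10-[(2R)-5-methyl-2-(prop-1-en-2-yl)hex-4-en-1-yl]-4-phenyl-3,4,7,8-tetrahydro-2H-pyrano[3,2-g]chromene-2,5,6(10H)-trione | C=C(C)[C@H](CC=C(C)C)C[C@]1(CC=C(C)C)C2=C([C@H](c3ccccc3)CC(=O)O2)C(=O)C2=C1O[C@H](C)[C@@H](C)C2=O | intermediate
22 | (3S)-3-[(2R,3R,8S)-5-hydroxy-2,3-dimethyl-8-(3-methylbut-2-en-1-yl)-8-[(2R)-5-methyl-2-(prop-1-en-2-yl)hex-4-en-1-yl]-4,7-dioxo-3,4,7,8-tetrahydro-2H-chromen-6-yl]-3-phenylpropanoic acid | C=C(C)[C@H](CC=C(C)C)C[C@]1(CC=C(C)C)C(=O)C([C@@H](CC(=O)O)c2ccccc2)=C(O)C2=C1O[C@H](C)[C@@H](C)C2=O | target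

**Step count**

Total: 13 steps. Longest linear sequence: 10 steps (steps 1–6, then 10–13); steps 7–9 form the convergent branch.

**Steps most likely to fail, with fallbacks**

Step 10. After the first C–C bond is formed, silyl transfer to the sulfinyl enolate may outrun ring closure onto the ketene-acetal carbon, leaving only the open Michael adduct, or the diene may be protodesilylated before it reacts. The fallback is a two-stage ionic annulation that sets out from 10 and 15. A Me3SiOTf-catalysed vinylogous Mukaiyama–Michael addition at −78 °C with aqueous work-up would give the open-chain adduct methyl (6R)-4-[(5R,6R)-5,6-dimethyl-4-oxo-3-(phenylsulfinyl)tetrahydro-2H-pyran-2-yl]-9-methyl-3-oxo-6-(prop-1-en-2-yl)dec-8-enoate F1 (mixture at the transient centres). Treatment with NaOMe in MeOH at 0 °C to rt would effect Dieckmann condensation of the α-sulfinyl ketone enolate onto the ester, and warming to 50 °C would eliminate the sulfoxide and aromatise. The sequence comes back to the route at 17.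

Step 12. The palladium-catalysed prenylation may show poor facial selectivity at C8 if substrate and ligand are mismatched, may stall at the O-prenyl ether, or may suffer slow ionisation of the prenyl donor. The fallback sets out from 19 and replaces intermolecular allylation by a sigmatropic relay. O-Alkylation of the 5-hydroxyl with prenyl bromide 4 and K2CO3 in acetone would give (4S,7R,8R)-7,8-dimethyl-5-[(3-methylbut-2-en-1-yl)oxy]-10-[(2R)-5-methyl-2-(prop-1-en-2-yl)hex-4-en-1-yl]-4-phenyl-3,4,7,8-tetrahydro-2H,6H-pyrano[3,2-g]chromene-2,6-dione F2. Heating F2 in N,N-diethylaniline at 130 °C should trigger a para-Claisen (Claisen then Cope) migration O5 to C6 to C8, which places the linear prenyl group on C8 with dearomatisation. The sequence comes back to the route at 21 after chromatographic removal of the C8 epimer, since this relay offers no facial control.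

Step 11. The acyl azolium may simply O-acylate the phenols without C–C bond formation, or the carbene catalyst may give low enantioselectivity on this hindered acylphloroglucinol. The fallback sets out from 17 and uses iminium activation instead. (E)-Cinnamaldehyde with (S)-α,α-diphenylprolinol trimethylsilyl ether and benzoic acid in toluene should effect Friedel–Crafts-type conjugate addition at C6 and hemiacetal closure on O7. This would give the lactol (4S,7R,8R)-2,5-dihydroxy-7,8-dimethyl-10-[(2R)-5-methyl-2-(prop-1-en-2-yl)hex-4-en-1-yl]-4-phenyl-3,4,7,8-tetrahydro-2H,6H-pyrano[3,2-g]chromen-6-one F3 (anomeric mixture). Oxidation with pyridinium chlorochromate and NaOAc in CH2Cl2 comes back to the route at 19.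

**Further compounds**

F1 | step 10 | methyl (6R)-4-[(5R,6R)-5,6-dimethyl-4-oxo-3-(phenylsulfinyl)tetrahydro-2H-pyran-2-yl]-9-methyl-3-oxo-6-(prop-1-en-2-yl)dec-8-enoate | C=C(C)[C@H](CC=C(C)C)CC(C(=O)CC(=O)OC)C1O[C@H](C)[C@@H](C)C(=O)C1S(=O)c1ccccc1
F2 | step 12 | (4S,7R,8R)-7,8-dimethyl-5-[(3-methylbut-2-en-1-yl)oxy]-10-[(2R)-5-methyl-2-(prop-1-en-2-yl)hex-4-en-1-yl]-4-phenyl-3,4,7,8-tetrahydro-2H,6H-pyrano[3,2-g]chromene-2,6-dione | C=C(C)[C@H](CC=C(C)C)Cc1c2OC(=O)C[C@@H](c3ccccc3)c2c(OCC=C(C)C)c2c1O[C@H](C)[C@@H](C)C2=O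
F3 | step 11 | (4S,7R,8R)-2,5-dihydroxy-7,8-dimethyl-10-[(2R)-5-methyl-2-(prop-1-en-2-yl)hex-4-en-1-yl]-4-phenyl-3,4,7,8-tetrahydro-2H,6H-pyrano[3,2-g]chromen-6-one | C=C(C)[C@H](CC=C(C)C)Cc1c2OC(O)C[C@@H](c3ccccc3)c2c(O)c2c1O[C@H](C)[C@@H](C)C2=O
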